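## Analysis of the target

The target 16 is an open-chain tridepside: three benzene rings (A, B, C), each a 2,4-dioxygenated 6-methylbenzoyl (orsellinate) unit, are joined head to tail by two aryl ester bonds, from O4 of ring A to the carbonyl on C1 of ring B and from O4 of ring B to the carbonyl on C1 of ring C, and ring A ends in a methyl ester. There is no stereocentre and no lasting axial chirality, so the problem is one of constitution only. The sensitive groups are the two aryl ester links, which exchange or cleave under basic, nucleophilic or strongly Lewis acidic conditions, and the four free phenols. The difficulty is repetition: three near-identical rings carry six oxygen functions, of which only the 4-oxygens of rings A and B may be acylated, and each acyl carbon is flanked by two ortho substituents and reacts slowly. Each 2-hydroxyl is hydrogen-bonded to its own ester carbonyl and is therefore a poorer nucleophile than a 4-hydroxyl; this is the handle for every regioselective acylation. The strategy rests on ring B, whose C1 carries the ester carbon, C2 and C4 oxygen, C6 methyl, and C3 and C5 hydrogen. A but-2-ynoate supplies C1, C6 and the methyl, and a 1,1,3-trioxygenated butadiene supplies C2 to C5. If the ynoate is the O4 ester of ring A, ring B is formed already attached to ring A and with O2 and O4 chemically different.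

## Retrosynthetic reasoning

**16 to 15.** The last operation removes protecting groups only: the two benzyl ethers on ring C and the methyl ether on O2 of ring B. All three are cleaved on the alkyl side of oxygen by one Lewis acid. Ring C can then be introduced with both oxygens masked, so its acid can be activated, and ring B keeps the O2 substituent it is formed with. The forward step must break three ether bonds and leave two aryl esters and one methyl ester intact. Chelation of the methyl ether to the neighbouring carbonyl and the lability of benzyl ethers make this plausible.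

**15 to 11 and 14.** The ester bond between O4 of ring B and the carbonyl carbon of ring C is cut. In 11 the only unchelated hydroxyl is O4 of ring B; O2 of ring B is a methyl ether and O2 of ring A is hydrogen-bonded to the methyl ester. The cut is convergent and the forward acylation needs no extra protection. It must bring a di-ortho-substituted aroyl chloride onto a moderately nucleophilic phenol.

**14 to 13 to 12 to 1.** Ring C is traced through its acid 13 and the dibenzylated ester 12 to methyl orsellinate 1, which is also the source of ring A. One commercial compound then supplies two of the three rings. The benzyl ethers suppress decarboxylation and allow the acid to be activated.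

**11 to 3 and 7 (key disconnection).** The C1–C2 and C5–C6 bonds of ring B are cut. Cutting the A–B ester bond instead would require a ring B acid with O2 and O4 differently protected, which costs several steps. Cutting the ring gives two small pieces, and the polarity of the cycloaddition sets the O2/O4 difference. Forward, the phenol of 3 is masked in the flask as 8; diene 7 adds to give 9; 9 aromatises to 10; work-up gives 11.

**3 to 1 and 2.** The ester bond between O4 of ring A and the ynoate carbonyl is cut. The forward reaction must acylate O4 and not the chelated O2, without conjugate addition to the triple bond.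

**7 to 6 to 4 and 5.** The diene is the silyl dienol ether of enone 6. The C2–C3 bond of 6 is cut to give ketene acetal 4 and acid chloride 5. The forward steps are a C-acylation and a kinetic enol silylation.

## Alternatives that were turned down

**Alternative 1:** The C1–C(=O) and C(=O)–O bonds of the ring B–C ester are cut together. Forward, the aryl iodide 1,5-bis(benzyloxy)-2-iodo-3-methylbenzene A2, carbon monoxide A3 and the O4 hydroxyl of the ring A–B didepside A4 would be joined under catalysis by Pd(PPh3)4, a complex of zerovalent palladium. The product would be A1, the ring C dibenzyl ether of the target.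
- For it: no hindered acid or acid chloride is needed, and A1 needs only hydrogenolysis at the end. That endgame is milder than the Lewis acid step of the chosen route, so on this point the alternative is stronger.
- Against it: oxidative addition into the electron-rich, di-ortho-substituted iodide A2 is slow, and the hindered acyl-palladium species must be captured by a phenol deactivated by a para acyl group. The base needed makes phenoxides, which can attack the existing aryl ester bond.
- Comparison: the alternative builds no ring. A4 must still be made by a separate depside synthesis, so it replaces only the simplest step of the chosen route (11 plus 14). The chosen route offers instead one step that builds ring B, its ester bond and its O2/O4 difference together.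

**Alternative 2:** The three C2–O bonds are cut. Forward, the tridepside A6, assembled from 4-hydroxy-2-methylbenzoic acid A5, would be hydroxylated at the one free ortho C–H of each benzoyl ring by ester-directed C–H activation. The product would be the ring C 4-O-acetate A7 of the target.
- For it: the monomer A5 is simpler than an orsellinate, no chelated hydroxyl has to be distinguished during chain assembly, and the site on each ring is unambiguous because the other ortho position carries methyl. In protecting-group economy it is at least as good as the chosen route.
- Against it: three C–H oxidations must all go to completion on one molecule of A6. An aryl ester carbonyl can also direct the metal to the ortho positions of the phenoxy ring it is attached to, so rings A and B have competing sites. The oxidising, acidic medium and the final deacetylation of A7 both endanger the depside bonds.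
- Comparison: the chosen route needs one demanding bond-forming event with polarity-controlled regiochemistry, not three with directing-group ambiguity.

**Alternative 3:** Ring C is cut at C5–C6, C2–C3, C4–C5 and C1–C2. Forward, the diazoketone A8, in which O4 of ring B of A4 carries an (E)-5-diazo-3-methyl-4-oxopent-2-enoyl group, would undergo Wolff rearrangement to the vinylketene A10. (2+2) addition of (triisopropylsilyloxy)ethyne A9, four-electron ring opening and six-electron closure would give A11, the ring C 4-O-triisopropylsilyl ether of the target.
- For it: it forms more skeletal bonds in its key step than the chosen route, gives ring C with O2 free and O4 silylated, and ends with a fluoride deprotection. On bond count and mildness of the last step it is stronger.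
- Against it: A8 contains a diazo group conjugated to an electron-poor alkene and is prone to dipolar self-reaction. The usual preparations of a diazoketone (diazo transfer under strong base, or acylation of a diazoalkane) do not tolerate the free phenols and aryl esters of A4. The four-stage cascade would be run last, on the most valuable intermediate.
- Comparison: the chosen route places its ring-forming step early, on a small and cheap substrate.

Key step: step 4

Remark on the chemistry: methyl orsellinate 1 is used as the commercial source of both ring A and ring C, and the silylated intermediates of step 4 are handled in one flask.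

## Route

**Step 1**
Reactants: 1 methyl orsellinate (methyl 2,4-dihydroxy-6-methylbenzoate); 2 but-2-ynoic acid
Product: 3 methyl 4-(but-2-ynoyloxy)-2-hydroxy-6-methylbenzoate
Conditions: DCC, DMAP (cat.), CH2Cl2, 0 °C to rt
Reagents that add atoms: none
Why: Steglich esterification; the 4-hydroxyl is the more acidic and unhindered phenol while the 2-hydroxyl is hydrogen-bonded to the ester carbonyl, so one equivalent of acid should acylate O4 only, and low temperature with catalytic DMAP limits conjugate addition to the ynoate.

**Step 2**
Reactants: 4 1,1-dimethoxyethene; 5 acetyl chloride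
Product: 6 4,4-dimethoxybut-3-en-2-one
Conditions: Et3N, Et2O, 0 °C to rt; filtration, distillation
Reagents that add atoms: none
Why: C-acylation of a ketene acetal by an acid chloride; the amine removes the proton from the dialkoxycarbenium intermediate, which regenerates the push–pull ketene acetal before chloride can demethylate it.

**Step 3**
Reactants: 6 4,4-dimethoxybut-3-en-2-one
Product: 7 1,1-dimethoxy-3-(trimethylsilyloxy)buta-1,3-diene
Conditions: LiN(iPr)2, THF, −78 °C; Me3SiCl, −78 °C to rt; non-aqueous work-up, distillation
Reagents that add atoms: chlorotrimethylsilane, C[Si](C)(C)Cl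
Why: Kinetic enolisation at the methyl group, the only acidic C–H, followed by O-silylation gives the cross-conjugated silyl dienol ether; the work-up avoids water because the diene hydrolyses easily.

**Step 4**
Reactants: 3 methyl 4-(but-2-ynoyloxy)-2-hydroxy-6-methylbenzoate; 7 1,1-dimethoxy-3-(trimethylsilyloxy)buta-1,3-diene
Product: 11 methyl 2-hydroxy-4-[(4-hydroxy-2-methoxy-6-methylbenzoyl)oxy]-6-methylbenzoate, via ring A trimethylsilyl ether 8 (not isolated), via cyclohexa-1,4-diene ketal cycloadduct 9 (not isolated), via bis(trimethylsilyl) ether of the didepside 10 (not isolated)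
Conditions: N,O-bis(trimethylsilyl)acetamide, PhMe, 60 °C, then concentrate; 7 (2.5 equiv), PhMe, 110 °C, sealed tube; 1 M HCl, THF, 0 °C
Reagents that add atoms: none
Why: The phenol of 3 is first silylated to 8 so that its proton cannot destroy the acid-labile diene; 7 then adds to the ynoate of 8 in a thermal, asynchronous (4+2) cycloaddition of normal electron demand. The closest known reaction type is the Diels–Alder benzannulation of 1,1-dialkoxy-3-silyloxybutadienes with alkynoates to resorcylate esters. Ring B is closed as a six-membered carbocycle by intermolecular (4+2) cycloaddition, forming C5–C6 and C1–C2, and the doubly allylic ketal 9 then loses methanol to give the aromatic 10. No stereocentre has to be controlled, since the sp3 carbons of 9 become aromatic. The step needs regioselectivity, and polarity provides it: the CH2 terminus of 7, which carries the largest HOMO coefficient, bonds to the methyl-bearing β-carbon of the ynoate and the ketene acetal carbon bonds to the α-carbon, so methoxy ends up ortho and silyloxy para to the ester carbon with methyl at C6. The aryl ester makes the alkyne more electron-poor than an alkyl ester would, which should partly offset the retarding β-methyl group, and the neutral thermal conditions leave the ester bond alone. Dilute acid on work-up cleaves both aryl silyl ethers and gives 11, with O2 of ring B as the methyl ether and O4 free.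

**Step 5**
Reactants: 1 methyl orsellinate
Product: 12 methyl 2,4-bis(benzyloxy)-6-methylbenzoate
Conditions: BnBr (2.5 equiv), K2CO3, DMF, 60 °C
Reagents that add atoms: benzyl bromide, BrCc1ccccc1
Why: Williamson ether synthesis; excess halide and warming in a dipolar solvent also alkylate the chelated 2-hydroxyl.

**Step 6**
Reactants: 12 methyl 2,4-bis(benzyloxy)-6-methylbenzoate
Product: 13 2,4-bis(benzyloxy)-6-methylbenzoic acid
Conditions: KOH, DMSO–H2O, 90 °C; then cold aq. HCl
Reagents that add atoms: potassium hydroxide (hydroxide oxygen), [K+].[OH-]
Why: Saponification of a hindered benzoate, which needs poorly solvated hydroxide and heat; benzyl ethers are stable to base, and the etherified acid does not decarboxylate as the free dihydroxy acid would.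

**Step 7**
Reactants: 13 2,4-bis(benzyloxy)-6-methylbenzoic acid
Product: 14 2,4-bis(benzyloxy)-6-methylbenzoyl chloride
Conditions: (COCl)2, DMF (cat.), CH2Cl2, 0 °C to rt; evaporate, use crude
Reagents that add atoms: oxalyl chloride, O=C(Cl)C(=O)Cl
Why: Acid chloride formation through the Vilsmeier-type chloroiminium catalyst; the conditions are mild and leave the benzyl ethers intact.

**Step 8**
Reactants: 11 methyl 2-hydroxy-4-[(4-hydroxy-2-methoxy-6-methylbenzoyl)oxy]-6-methylbenzoate; 14 2,4-bis(benzyloxy)-6-methylbenzoyl chloride
Product: 15 methyl 4-({4-[(2,4-bis(benzyloxy)-6-methylbenzoyl)oxy]-2-methoxy-6-methylbenzoyl}oxy)-2-hydroxy-6-methylbenzoate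
Conditions: Et3N, DMAP (cat.), CH2Cl2, 0 °C to rt
Reagents that add atoms: none
Why: DMAP-catalysed O-acylation of a phenol by an aroyl chloride; O4 of ring B is the only hydroxyl of 11 not tied up in a hydrogen bond to a carbonyl, so it should be acylated in preference to the chelated 2-hydroxyl of ring A.

**Step 9**
Reactants: 15 methyl 4-({4-[(2,4-bis(benzyloxy)-6-methylbenzoyl)oxy]-2-methoxy-6-methylbenzoyl}oxy)-2-hydroxy-6-methylbenzoate
Product: 16 the target, methyl 4-({4-[(2,4-dihydroxy-6-methylbenzoyl)oxy]-2-hydroxy-6-methylbenzoyl}oxy)-2-hydroxy-6-methylbenzoate
Conditions: BCl3 (6 equiv), pentamethylbenzene, CH2Cl2, −78 to 0 °C; then H2O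
Reagents that add atoms: none
Why: Lewis acid ether cleavage; BCl3 removes aryl benzyl ethers at low temperature, with pentamethylbenzene trapping the benzyl cations, and cleaves the methyl ether that chelates boron together with the ortho ester carbonyl, while the aryl and methyl esters should survive at or below 0 °C.

## Compound list

1 | methyl orsellinate (methyl 2,4-dihydroxy-6-methylbenzoate) | COC(=O)c1c(C)cc(O)cc1O | starting material
2 | but-2-ynoic acid | CC#CC(=O)O | starting material
3 | methyl 4-(but-2-ynoyloxy)-2-hydroxy-6-methylbenzoate | COC(=O)c1c(C)cc(OC(=O)C#CC)cc1O | intermediate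
4 | 1,1-dimethoxyethene | C=C(OC)OC | starting material
5 | acetyl chloride | CC(=O)Cl | starting material
6 | 4,4-dimethoxybut-3-en-2-one | CC(=O)C=C(OC)OC | intermediate
7 | 1,1-dimethoxy-3-(trimethylsilyloxy)buta-1,3-diene | COC(OC)=CC(=C)O[Si](C)(C)C | intermediate
8 | methyl 4-(but-2-ynoyloxy)-6-methyl-2-(trimethylsilyloxy)benzoate (not isolated) | COC(=O)c1c(C)cc(OC(=O)C#CC)cc1O[Si](C)(C)C | intermediate
9 | 4-(methoxycarbonyl)-3-methyl-5-(trimethylsilyloxy)phenyl 6,6-dimethoxy-2-methyl-4-(trimethylsilyloxy)cyclohexa-1,4-diene-1-carboxylate (not isolated) | COC(=O)c1c(C)cc(OC(=O)C2=C(C)CC(O[Si](C)(C)C)=CC2(OC)OC)cc1O[Si](C)(C)C | intermediate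
10 | methyl 4-{[2-methoxy-6-methyl-4-(trimethylsilyloxy)benzoyl]oxy}-6-methyl-2-(trimethylsilyloxy)benzoate (not isolated) | COC(=O)c1c(C)cc(OC(=O)c2c(C)cc(O[Si](C)(C)C)cc2OC)cc1O[Si](C)(C)C | intermediate
11 | methyl 2-hydroxy-4-[(4-hydroxy-2-methoxy-6-methylbenzoyl)oxy]-6-methylbenzoate | COC(=O)c1c(C)cc(OC(=O)c2c(C)cc(O)cc2OC)cc1O | intermediate
12 | methyl 2,4-bis(benzyloxy)-6-methylbenzoate | COC(=O)c1c(C)cc(OCc2ccccc2)cc1OCc1ccccc1 | intermediate
13 | 2,4-bis(benzyloxy)-6-methylbenzoic acid | Cc1cc(OCc2ccccc2)cc(OCc2ccccc2)c1C(=O)O | intermediate
14 | 2,4-bis(benzyloxy)-6-methylbenzoyl chloride | Cc1cc(OCc2ccccc2)cc(OCc2ccccc2)c1C(Cl)=O | intermediate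
15 | methyl 4-({4-[(2,4-bis(benzyloxy)-6-methylbenzoyl)oxy]-2-methoxy-6-methylbenzoyl}oxy)-2-hydroxy-6-methylbenzoate | COC(=O)c1c(C)cc(OC(=O)c2c(C)cc(OC(=O)c3c(C)cc(OCc4ccccc4)cc3OCc3ccccc3)cc2OC)cc1O | intermediate
16 | methyl 4-({4-[(2,4-dihydroxy-6-methylbenzoyl)oxy]-2-hydroxy-6-methylbenzoyl}oxy)-2-hydroxy-6-methylbenzoate | COC(=O)c1c(C)cc(OC(=O)c2c(C)cc(OC(=O)c3c(C)cc(O)cc3O)cc2O)cc1O | target

## Step count and risk

Total step count: 9. Longest linear sequence: 5 steps (steps 2, 3, 4, 8, 9, or equally steps 5, 6, 7, 8, 9).

**Step 4 (key step).**
- What may go wrong: cycloaddition to a β-methyl ynoate is slow, and at the temperature it needs the diene may be lost by desilylation or proton transfer before it reacts. The nucleophilic diene may also attack the activated aryl ester carbonyl and expel ring A as its phenoxide.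
- Fallback: the fallback sets out from 7 and 1 and returns at 11. Ring B would be built on the simplest ester of the same class and attached to ring A afterwards. Diene 7 is heated with commercial methyl but-2-ynoate and worked up with dilute acid to give methyl 4-hydroxy-2-methoxy-6-methylbenzoate F1. Benzylation (BnBr, K2CO3, DMF) gives methyl 4-(benzyloxy)-2-methoxy-6-methylbenzoate F2. KOH in aqueous DMSO gives 4-(benzyloxy)-2-methoxy-6-methylbenzoic acid F3, and oxalyl chloride with catalytic DMF gives 4-(benzyloxy)-2-methoxy-6-methylbenzoyl chloride F4. Acylation of 1 at O4 (Et3N, catalytic DMAP, CH2Cl2) gives methyl 4-{[4-(benzyloxy)-2-methoxy-6-methylbenzoyl]oxy}-2-hydroxy-6-methylbenzoate F5, and hydrogenolysis (H2, Pd/C, EtOAc) gives 11.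

**Step 2.**
- What may go wrong: the amine may dehydrochlorinate the acid chloride to a ketene, the ketene acetal may oligomerise under acid, and chloride may demethylate the cationic intermediate. All three consume material before the enone forms.
- Fallback: the fallback sets out from 5 and returns at 6. Friedel–Crafts addition of 5 to 1,1-dichloroethene (AlCl3, CH2Cl2) gives 4,4,4-trichlorobutan-2-one F6. This loses hydrogen chloride on distillation to give 4,4-dichlorobut-3-en-2-one F7. Two addition–elimination steps with NaOMe in methanol then give 6.

**Step 8.**
- What may go wrong: acyl transfer from the di-ortho-substituted aroyl chloride may be slow. The phenoxide formed under basic conditions may then attack the existing depside bond and scramble the esters, or the chelated hydroxyl of ring A may be acylated as well.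
- Fallback: the fallback sets out from 13 and 11 and returns at 15; it replaces base-mediated acyl chloride chemistry with acid-mediated acyl transfer. Acid 13 is treated with trifluoroacetic anhydride in toluene to form 2,4-bis(benzyloxy)-6-methylbenzoic trifluoroacetic anhydride F8. Its acylium-like carbonyl is taken up by O4 of ring B of 11 without any phenoxide being present, and aqueous work-up gives 15.

**Step 9.**
- What may go wrong: benzyl cations may C-alkylate the electron-rich ring C. The chelated methyl ether may cleave incompletely at the low temperature that protects the esters, and warming risks cleaving the methyl ester or the depside bonds.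
- Fallback: the fallback sets out from 15 and returns at 16; it separates the two kinds of ether cleavage. Hydrogenolysis of 15 (H2, Pd/C, EtOAc) removes both benzyl groups without cations and gives methyl 4-({4-[(2,4-dihydroxy-6-methylbenzoyl)oxy]-2-methoxy-6-methylbenzoyl}oxy)-2-hydroxy-6-methylbenzoate F9. BCl3 in CH2Cl2 from −78 to 0 °C then cleaves only the chelated methyl ether and gives 16.

## Further compounds

F1 | step 4 | methyl 4-hydroxy-2-methoxy-6-methylbenzoate | COC(=O)c1c(C)cc(O)cc1OC
F2 | step 4 | methyl 4-(benzyloxy)-2-methoxy-6-methylbenzoate | COC(=O)c1c(C)cc(OCc2ccccc2)cc1OC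
F3 | step 4 | 4-(benzyloxy)-2-methoxy-6-methylbenzoic acid | COc1cc(OCc2ccccc2)cc(C)c1C(=O)O
F4 | step 4 | 4-(benzyloxy)-2-methoxy-6-methylbenzoyl chloride | COc1cc(OCc2ccccc2)cc(C)c1C(Cl)=O
F5 | step 4 | methyl 4-{[4-(benzyloxy)-2-methoxy-6-methylbenzoyl]oxy}-2-hydroxy-6-methylbenzoate | COC(=O)c1c(C)cc(OC(=O)c2c(C)cc(OCc3ccccc3)cc2OC)cc1O
F6 | step 2 | 4,4,4-trichlorobutan-2-one | CC(=O)CC(Cl)(Cl)Cl
F7 | step 2 | 4,4-dichlorobut-3-en-2-one | CC(=O)C=C(Cl)Cl
F8 | step 8 | 2,4-bis(benzyloxy)-6-methylbenzoic trifluoroacetic anhydride | Cc1cc(OCc2ccccc2)cc(OCc2ccccc2)c1C(=O)OC(=O)C(F)(F)F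
F9 | step 9 | methyl 4-({4-[(2,4-dihydroxy-6-methylbenzoyl)oxy]-2-methoxy-6-methylbenzoyl}oxy)-2-hydroxy-6-methylbenzoate | COC(=O)c1c(C)cc(OC(=O)c2c(C)cc(OC(=O)c3c(C)cc(O)cc3O)cc2OC)cc1O
A1 | alternative 1 | methyl 4-({4-[(2,4-bis(benzyloxy)-6-methylbenzoyl)oxy]-2-hydroxy-6-methylbenzoyl}oxy)-2-hydroxy-6-methylbenzoate | COC(=O)c1c(C)cc(OC(=O)c2c(C)cc(OC(=O)c3c(C)cc(OCc4ccccc4)cc3OCc3ccccc3)cc2O)cc1O
A2 | alternative 1 | 1,5-bis(benzyloxy)-2-iodo-3-methylbenzene | Cc1cc(OCc2ccccc2)cc(OCc2ccccc2)c1I
A3 | alternative 1 | carbon monoxide | [C-]#[O+]
A4 | alternative 1 | methyl 4-[(2,4-dihydroxy-6-methylbenzoyl)oxy]-2-hydroxy-6-methylbenzoate | COC(=O)c1c(C)cc(OC(=O)c2c(C)cc(O)cc2O)cc1O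
A5 | alternative 2 | 4-hydroxy-2-methylbenzoic acid | Cc1cc(O)ccc1C(=O)O
A6 | alternative 2 | methyl 4-({4-[(4-acetoxy-2-methylbenzoyl)oxy]-2-methylbenzoyl}oxy)-2-methylbenzoate | COC(=O)c1c(C)cc(OC(=O)c2c(C)cc(OC(=O)c3c(C)cc(OC(C)=O)cc3)cc2)cc1
A7 | alternative 2 | methyl 4-({4-[(4-acetoxy-2-hydroxy-6-methylbenzoyl)oxy]-2-hydroxy-6-methylbenzoyl}oxy)-2-hydroxy-6-methylbenzoate | COC(=O)c1c(C)cc(OC(=O)c2c(C)cc(OC(=O)c3c(C)cc(OC(C)=O)cc3O)cc2O)cc1O
A8 | alternative 3 | methyl 4-({4-[((E)-5-diazo-3-methyl-4-oxopent-2-enoyl)oxy]-2-hydroxy-6-methylbenzoyl}oxy)-2-hydroxy-6-methylbenzoate | COC(=O)c1c(C)cc(OC(=O)c2c(C)cc(OC(=O)/C=C(\C)C(=O)C=[N+]=[N-])cc2O)cc1O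
A9 | alternative 3 | (triisopropylsilyloxy)ethyne | C#CO[Si](C(C)C)(C(C)C)C(C)C
A10 | alternative 3 | methyl 2-hydroxy-4-({2-hydroxy-6-methyl-4-[((E)-3-methyl-5-oxopenta-2,4-dienoyl)oxy]benzoyl}oxy)-6-methylbenzoate | COC(=O)c1c(C)cc(OC(=O)c2c(C)cc(OC(=O)/C=C(\C)C=C=O)cc2O)cc1O
A11 | alternative 3 | methyl 2-hydroxy-4-({2-hydroxy-4-[(2-hydroxy-6-methyl-4-(triisopropylsilyloxy)benzoyl)oxy]-6-methylbenzoyl}oxy)-6-methylbenzoate | COC(=O)c1c(C)cc(OC(=O)c2c(C)cc(OC(=O)c3c(C)cc(O[Si](C(C)C)(C(C)C)C(C)C)cc3O)cc2O)cc1O
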